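Rings are lettered along the chain from A (the 2-aryloxyphloroglucinol end) to D (the 3,4,5-trihydroxyphenoxy end), and the carbons of ring A are numbered 1 to 6 from the carbon that carries the ether oxygen to ring B. The route rests on ring A: its carbon 1 lies between the hydroxylated carbons 2 and 6, so carbon 1 with its oxygen is read as C2 of a malonate, carbons 2 and 6 as the two ester carbons of that malonate, and carbons 3, 4 and 5 as the inner carbons of a 3-oxoglutarate.
Ring A is formed last: the bonds between its carbons 2 and 3 and between its carbons 6 and 5 are cut back to a diethyl 2-(aryloxy)malonate and diethyl 3-oxopentanedioate (double Claisen annulation), followed by de-esterification, decarboxylation and cleavage of seven methyl ethers.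
The ether bond at carbon 1 of ring A goes back to SN2 alkylation of the heptamethylated ring B–C–D phenol with diethyl chloromalonate.
The ring B–C ether comes from copper-catalysed coupling of the ring C–D phenol with 2-bromo-3,5-dimethoxybenzaldehyde, and the ring C–D ether from Chan–Lam coupling of syringaldehyde with (3,4,5-trimethoxyphenyl)boronic acid. Each formyl group then becomes the next phenol by Baeyer–Villiger oxidation.
Rings B, C and D are bought as benzenes; ring A is the only ring that is built.

Key step: step 7

Remark: the target has no stereocenter and its diaryl ether bonds rotate freely, so nothing stereochemical has to be set. "Ar" below is the ring B–C–D group 2-[3,5-dimethoxy-4-(3,4,5-trimethoxyphenoxy)phenoxy]-3,5-dimethoxyphenyl.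

Step 1
Reactants: 1 4-hydroxy-3,5-dimethoxybenzaldehyde (syringaldehyde); 2 (3,4,5-trimethoxyphenyl)boronic acid
Product: 3 3,5-dimethoxy-4-(3,4,5-trimethoxyphenoxy)benzaldehyde
Conditions: Cu(OAc)2 (1 equiv, reoxidized by air), pyridine (5 equiv), 4 Å MS, CH2Cl2, dry air, rt; 2 (2 equiv) added in portions
Reagents that add atoms: none
Why: Chan–Lam oxidative O-arylation, in which the unhindered, electron-rich boronic acid transfers its aryl group to divalent copper and the copper phenoxide then forms the C–O bond; phenols with two ortho substituents are accepted in this coupling (as in thyronine-type ether syntheses), and the formyl group is inert at room temperature.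

Step 2
Reactants: 3 3,5-dimethoxy-4-(3,4,5-trimethoxyphenoxy)benzaldehyde
Product: 5 3,5-dimethoxy-4-(3,4,5-trimethoxyphenoxy)phenol, via aryl formate 4 (not isolated)
Conditions: mCPBA (1.3 equiv), CH2Cl2, 0 °C to rt; aq. NaHCO3 wash; then K2CO3 (cat.), MeOH, rt
Reagents that add atoms: mCPBA, O=C(OO)c1cccc(Cl)c1
Why: Baeyer–Villiger oxidation in which the aryl group migrates in preference to hydride because the para aryloxy oxygen stabilizes the migrating ring (as in the conversion of 3,4,5-trialkoxybenzaldehydes into phenols), followed by transesterification of the formate to methanol.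

Step 3
Reactants: 6 3,5-dimethoxybenzaldehyde
Product: 7 2-bromo-3,5-dimethoxybenzaldehyde
Conditions: NBS (1.05 equiv), MeCN, 0 °C to rt
Reagents that add atoms: N-bromosuccinimide, O=C1CCC(=O)N1Br
Why: Electrophilic aromatic bromination at C2, which is ortho to one methoxy group and para to the other and less shielded than C4 between the two methoxy groups; the formyl group and the new bromine slow a second bromination.

Step 4
Reactants: 5 3,5-dimethoxy-4-(3,4,5-trimethoxyphenoxy)phenol; 7 2-bromo-3,5-dimethoxybenzaldehyde
Product: 8 2-[3,5-dimethoxy-4-(3,4,5-trimethoxyphenoxy)phenoxy]-3,5-dimethoxybenzaldehyde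
Conditions: CuI (10 mol%), picolinic acid (20 mol%), K3PO4 (2 equiv), DMSO, 90 °C, Ar
Reagents that add atoms: none
Why: Ullmann-type diaryl ether coupling under monovalent copper catalysis, in which the phenoxide of 5 has no ortho substituent and the bromide of 7 is activated towards copper insertion by its ortho formyl group, as in Ullmann condensations of phenols with 2-bromobenzaldehydes and 2-bromo-3-alkoxybenzoates.

Step 5
Reactants: 8 2-[3,5-dimethoxy-4-(3,4,5-trimethoxyphenoxy)phenoxy]-3,5-dimethoxybenzaldehyde
Product: 10 2-[3,5-dimethoxy-4-(3,4,5-trimethoxyphenoxy)phenoxy]-3,5-dimethoxyphenol (ArOH), via aryl formate 9 (not isolated)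
Conditions: mCPBA (1.3 equiv), CH2Cl2, 0 °C to rt; aq. NaHCO3 wash; then K2CO3 (cat.), MeOH, rt, Ar
Reagents that add atoms: mCPBA, O=C(OO)c1cccc(Cl)c1
Why: Baeyer–Villiger oxidation with aryl migration directed by the ortho aryloxy donor (the usual way from 2-aryloxybenzaldehydes to 2-aryloxyphenols), then methanolysis of the formate; the peracid is washed out before the oxidation-prone phenol is set free.

Step 6
Reactants: 10 2-[3,5-dimethoxy-4-(3,4,5-trimethoxyphenoxy)phenoxy]-3,5-dimethoxyphenol (ArOH); 11 diethyl 2-chloropropanedioate (diethyl chloromalonate)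
Product: 12 diethyl 2-(ArO)propanedioate
Conditions: K2CO3 (2 equiv), acetone, reflux
Reagents that add atoms: none
Why: Williamson ether synthesis by SN2 attack of the phenoxide on the doubly activated C–Cl carbon, the standard preparation of aryloxymalonates from phenols; the chloride is taken in place of the bromide because it does not transfer positive halogen to the electron-rich phenoxide.

Step 7
Reactants: 12 diethyl 2-(ArO)propanedioate; 13 diethyl 3-oxopentanedioate
Product: 15 diethyl 2,4,6-trihydroxy-5-(ArO)benzene-1,3-dicarboxylate, via open-chain triester 14 (not isolated)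
Conditions: 13 (2 equiv), NaOEt (2 equiv), EtOH, rt; add 12; EtOH distilled off against toluene, 105 °C, Ar; then cold 1 M HCl
Reagents that add atoms: none
Why: Proposed new method: the sodium enolate of 13 should be C-acylated by one ester group of 12 (intermolecular Claisen condensation) to give the triacylmethane 14, and the enolate of the remaining CH2 group of 14 should then attack the second malonate ester (Dieckmann condensation), which makes the bonds between carbons 2 and 3 and between carbons 6 and 5 of ring A and, after loss of two ethanol and enolization of the cyclohexane-1,3,5-trione, gives ring A with the ether from its carbon 1 to ring B already in place. The closest known reaction type is the alkoxide-mediated condensation of unsubstituted diethyl malonate with 3-oxoglutaric esters to phloroglucinol dicarboxylates, together with the double N-acylation of amidines by 2-aryloxymalonates under alkoxide, which shows that such a malonate survives alkoxide and gives up both ester groups; what is new is a malonate with an oxygen substituent at C2 as the partner for carbon acylation. Ring A closes in a 6-exo-trig mode at the ester carbonyl, and no stereocenter is formed. The step needs carbon acylation over oxygen acylation and cross-condensation over self-condensation of 13: all acylations are reversible under ethoxide, and only the doubly C-acylated ring can leave the equilibrium as an aromatic, doubly chelated salicylate-type phenoxide. One equivalent of base per 13 keeps 13 as its enolate, whose ketone is then a poor aldol acceptor, while the less acidic 12 stays mostly un-ionized and electrophilic, and removal of ethanol by distillation pulls both condensations forward.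

Step 8
Reactants: 15 diethyl 2,4,6-trihydroxy-5-(ArO)benzene-1,3-dicarboxylate
Product: 17 2-(ArO)benzene-1,3,5-triol, via trihydroxyisophthalic acid 16 (not isolated)
Conditions: 2 M aq. KOH (degassed), EtOH, reflux, Ar; then HCl to pH 1, 80 °C
Reagents that add atoms: none
Why: Saponification of the two salicylate-type esters and protodecarboxylation of the 2,4,6-trihydroxybenzoic acid units through ipso protonation of the keto tautomer, the classical way from phloroglucinol carboxylates to phloroglucinols; aryl methyl ethers and diaryl ethers are inert to aqueous base and dilute acid.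

Step 9
Reactants: 17 2-(ArO)benzene-1,3,5-triol
Product: 18 2-{2-[3,5-dihydroxy-4-(3,4,5-trihydroxyphenoxy)phenoxy]-3,5-dihydroxyphenoxy}benzene-1,3,5-triol (target)
Conditions: BBr3 (15 equiv), CH2Cl2, −78 °C to rt, Ar; then MeOH and H2O at 0 °C
Reagents that add atoms: none
Why: Lewis acid mediated cleavage of the seven aryl methyl ethers by bromide attack at the methyl group of the boron-complexed ether; the diaryl ether bonds offer no sp3 carbon for this attack and should stay intact.

Compound list
1 | 4-hydroxy-3,5-dimethoxybenzaldehyde (syringaldehyde) | O=Cc1cc(OC)c(O)c(OC)c1 | starting material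
2 | (3,4,5-trimethoxyphenyl)boronic acid | OB(O)c1cc(OC)c(OC)c(OC)c1 | starting material
3 | 3,5-dimethoxy-4-(3,4,5-trimethoxyphenoxy)benzaldehyde | O=Cc1cc(OC)c(Oc2cc(OC)c(OC)c(OC)c2)c(OC)c1 | intermediate
4 | 3,5-dimethoxy-4-(3,4,5-trimethoxyphenoxy)phenyl formate | O=COc1cc(OC)c(Oc2cc(OC)c(OC)c(OC)c2)c(OC)c1 | intermediate
5 | 3,5-dimethoxy-4-(3,4,5-trimethoxyphenoxy)phenol | Oc1cc(OC)c(Oc2cc(OC)c(OC)c(OC)c2)c(OC)c1 | intermediate
6 | 3,5-dimethoxybenzaldehyde | O=Cc1cc(OC)cc(OC)c1 | starting material
7 | 2-bromo-3,5-dimethoxybenzaldehyde | O=Cc1cc(OC)cc(OC)c1Br | intermediate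
8 | 2-[3,5-dimethoxy-4-(3,4,5-trimethoxyphenoxy)phenoxy]-3,5-dimethoxybenzaldehyde | O=Cc1cc(OC)cc(OC)c1Oc1cc(OC)c(Oc2cc(OC)c(OC)c(OC)c2)c(OC)c1 | intermediate
9 | 2-[3,5-dimethoxy-4-(3,4,5-trimethoxyphenoxy)phenoxy]-3,5-dimethoxyphenyl formate | O=COc1cc(OC)cc(OC)c1Oc1cc(OC)c(Oc2cc(OC)c(OC)c(OC)c2)c(OC)c1 | intermediate
10 | 2-[3,5-dimethoxy-4-(3,4,5-trimethoxyphenoxy)phenoxy]-3,5-dimethoxyphenol (ArOH) | Oc1cc(OC)cc(OC)c1Oc1cc(OC)c(Oc2cc(OC)c(OC)c(OC)c2)c(OC)c1 | intermediate
11 | diethyl 2-chloropropanedioate (diethyl chloromalonate) | CCOC(=O)C(Cl)C(=O)OCC | starting material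
12 | diethyl 2-{2-[3,5-dimethoxy-4-(3,4,5-trimethoxyphenoxy)phenoxy]-3,5-dimethoxyphenoxy}propanedioate | CCOC(=O)C(Oc1cc(OC)cc(OC)c1Oc1cc(OC)c(Oc2cc(OC)c(OC)c(OC)c2)c(OC)c1)C(=O)OCC | intermediate
13 | diethyl 3-oxopentanedioate | CCOC(=O)CC(=O)CC(=O)OCC | starting material
14 | diethyl 2-(ArO)-4-(ethoxycarbonyl)-3,5-dioxoheptanedioate | CCOC(=O)CC(=O)C(C(=O)OCC)C(=O)C(Oc1cc(OC)cc(OC)c1Oc1cc(OC)c(Oc2cc(OC)c(OC)c(OC)c2)c(OC)c1)C(=O)OCC | intermediate
15 | diethyl 2,4,6-trihydroxy-5-(ArO)benzene-1,3-dicarboxylate | CCOC(=O)c1c(O)c(C(=O)OCC)c(O)c(Oc2cc(OC)cc(OC)c2Oc2cc(OC)c(Oc3cc(OC)c(OC)c(OC)c3)c(OC)c2)c1O | intermediate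
16 | 2,4,6-trihydroxy-5-(ArO)benzene-1,3-dicarboxylic acid | OC(=O)c1c(O)c(C(=O)O)c(O)c(Oc2cc(OC)cc(OC)c2Oc2cc(OC)c(Oc3cc(OC)c(OC)c(OC)c3)c(OC)c2)c1O | intermediate
17 | 2-(ArO)benzene-1,3,5-triol (heptamethyl ether of the target) | Oc1cc(O)c(Oc2cc(OC)cc(OC)c2Oc2cc(OC)c(Oc3cc(OC)c(OC)c(OC)c3)c(OC)c2)c(O)c1 | intermediate
18 | 2-{2-[3,5-dihydroxy-4-(3,4,5-trihydroxyphenoxy)phenoxy]-3,5-dihydroxyphenoxy}benzene-1,3,5-triol | Oc1cc(O)c(Oc2cc(O)cc(O)c2Oc2cc(O)c(Oc3cc(O)c(O)c(O)c3)c(O)c2)c(O)c1 | target

Total step count: 9. Longest linear sequence: 8 steps (1, 2, 4, 5, 6, 7, 8, 9, from syringaldehyde 1).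

Steps most likely to fail

Step 7. Self-condensation of 13 (aldol and Claisen reactions leading to an orcinol-type triester) and enolization of 12, which switches off its ester carbonyls, may outrun the cross-acylation. Oxygen acylation may also divert material into pyranone-type products. The fallback gives up the annulation and brings ring A in as a ready-made benzene by the known chemistry of steps 4 and 5. It sets out from phenol 10: copper-catalysed coupling with bromide 7 (CuI, picolinic acid, K3PO4, DMSO, 100 °C) should give 2-(ArO)-3,5-dimethoxybenzaldehyde F1. Baeyer–Villiger oxidation (mCPBA, CH2Cl2) should give 2-(ArO)-3,5-dimethoxyphenyl formate F2, and methanolysis (K2CO3, MeOH) 2-(ArO)-3,5-dimethoxyphenol F3. BBr3 in CH2Cl2 then cleaves all nine methyl ethers, and the fallback comes back to the route at target 18.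

Step 4. Copper insertion at the bromide of 7, which is flanked by a formyl and a methoxy group, may be too slow, so that hydrodebromination of 7 and base-induced decay of the formyl group take over. The fallback reverses the roles of the partners: the crowded ring B carbon carries the nucleophilic oxygen and ring C the halide. It sets out from boronic acid 2, whose Chan–Lam coupling with 4-bromo-2,6-dimethoxyphenol (Cu(OAc)2, pyridine, 4 Å MS, CH2Cl2, air) should give 5-bromo-1,3-dimethoxy-2-(3,4,5-trimethoxyphenoxy)benzene F4. In parallel, commercial 2-hydroxy-4,6-dimethoxybenzaldehyde is benzylated (BnBr, K2CO3, DMF) to 2-(benzyloxy)-4,6-dimethoxybenzaldehyde F5. Baeyer–Villiger oxidation (mCPBA) gives 2-(benzyloxy)-4,6-dimethoxyphenyl formate F6, and methanolysis gives 2-(benzyloxy)-4,6-dimethoxyphenol F7. Coupling of F7 with F4 (CuI, picolinic acid, K3PO4, DMSO, 110 °C, a catalyst system that accepts phenols with two ortho substituents) should give 1-(benzyloxy)-2-[3,5-dimethoxy-4-(3,4,5-trimethoxyphenoxy)phenoxy]-3,5-dimethoxybenzene F8. Hydrogenolysis (H2, Pd/C, EtOAc) comes back to the route at phenol 10, so that steps 4 and 5 are bypassed.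

Step 1. C–O bond formation at the hindered, weakly nucleophilic phenoxide of 1 may be slower than oxidative homocoupling, protodeboronation and hydroxylation of 2, so that the boronic acid is used up without coupling. The fallback again reverses the polarity and replaces the oxidative coupling by a copper-catalysed substitution at an aryl bromide. It sets out from 2, which is converted with H2O2 and NaOH into 3,4,5-trimethoxyphenol F9 (also an article of commerce). The unhindered phenoxide of F9 is coupled with commercial 4-bromo-3,5-dimethoxybenzaldehyde, whose bromide is activated by the para formyl group (CuI, picolinic acid, K3PO4, DMSO, 100 °C), and the fallback comes back to the route at aldehyde 3.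

Further compounds
F1 | step 7 | 2-{2-[3,5-dimethoxy-4-(3,4,5-trimethoxyphenoxy)phenoxy]-3,5-dimethoxyphenoxy}-3,5-dimethoxybenzaldehyde | O=Cc1cc(OC)cc(OC)c1Oc1cc(OC)cc(OC)c1Oc1cc(OC)c(Oc2cc(OC)c(OC)c(OC)c2)c(OC)c1
F2 | step 7 | 2-{2-[3,5-dimethoxy-4-(3,4,5-trimethoxyphenoxy)phenoxy]-3,5-dimethoxyphenoxy}-3,5-dimethoxyphenyl formate | O=COc1cc(OC)cc(OC)c1Oc1cc(OC)cc(OC)c1Oc1cc(OC)c(Oc2cc(OC)c(OC)c(OC)c2)c(OC)c1
F3 | step 7 | 2-{2-[3,5-dimethoxy-4-(3,4,5-trimethoxyphenoxy)phenoxy]-3,5-dimethoxyphenoxy}-3,5-dimethoxyphenol | Oc1cc(OC)cc(OC)c1Oc1cc(OC)cc(OC)c1Oc1cc(OC)c(Oc2cc(OC)c(OC)c(OC)c2)c(OC)c1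
F4 | step 4 | 5-bromo-1,3-dimethoxy-2-(3,4,5-trimethoxyphenoxy)benzene | COc1cc(Br)cc(OC)c1Oc1cc(OC)c(OC)c(OC)c1
F5 | step 4 | 2-(benzyloxy)-4,6-dimethoxybenzaldehyde | O=Cc1c(OC)cc(OC)cc1OCc1ccccc1
F6 | step 4 | 2-(benzyloxy)-4,6-dimethoxyphenyl formate | O=COc1c(OC)cc(OC)cc1OCc1ccccc1
F7 | step 4 | 2-(benzyloxy)-4,6-dimethoxyphenol | Oc1c(OC)cc(OC)cc1OCc1ccccc1
F8 | step 4 | 1-(benzyloxy)-2-[3,5-dimethoxy-4-(3,4,5-trimethoxyphenoxy)phenoxy]-3,5-dimethoxybenzene | COc1cc(OC)c(Oc2cc(OC)c(Oc3cc(OC)c(OC)c(OC)c3)c(OC)c2)c(OCc2ccccc2)c1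
F9 | step 1 | 3,4,5-trimethoxyphenol | COc1cc(O)cc(OC)c1OC
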